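I decide to keep the books in fractions of the solid substrate charged, since the gas phase is held and this solid is the limiting reagent of each flask.

the same everywhere: gas phase 17 mM (held)

| run | solid substrate | temperature | remark | time |
|---|---|---|---|---|
| north | 0.0063 M | −1 °C | run made earlier |  |
| south-west | 0.050 M | 29 °C | run made earlier |  |
| violet | 0.012 M | 5 °C |  | 8.0 min |
| blue | 0.012 M | 25 °C |  | 8.0 min |
| amber | 0.040 M | 25 °C |  | 8.0 min |
| red | 0.020 M | 40 °C |  | 8.0 min |
| grey | 0.060 M | −15 °C |  | 8.0 min |

| run | time / min | target / % |
|---|---|---|
| north | 1.50 | 47.2 |
| north | 4.00 | 93.6 |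
| north | 10.0 | 101.3 |
| north | 20.0 | 99.2 |
| south-west | 0.417 | 3.6 |
| south-west | 1.00 | 8.2 |
| south-west | 2.50 | 19.2 |
| south-west | 6.00 | 52.2 |

(standard deviation of a reading: 1 percentage point)

- ranking by amount of target, in percent of the solid substrate charged, from high to low, at 8.0 min (violet / blue / amber / red / grey)
- the amount of target, in percent of the solid substrate charged of the flask you put first, at 8.0 min
- the amount of target, in percent of the solid substrate charged of the flask you put last, at 8.0 min

- at the start none of the gas phase is in solution
- at the start none of the solid substrate is in solution
- what has only dissolved of solid substrate counts as not reacted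
- a reading or a percentage of target counts all its forms, free or not

South-west gains 0.0820 min⁻¹ of its charge per minute up to 1.00 min and 0.0870 min⁻¹ on average up to 6.00 min, a nearly straight line. I read this as a steady feed of target while solid remains, pseudo-zero-order in the charge. I take the feed from the longest south-west reading and the first north reading, when north still climbs steeply:

south-west, 29 °C: feed 0.00435 M min⁻¹

north, −1 °C: feed 0.00198 M min⁻¹

I carry the logarithm of the feed in a straight line through these two temperatures, beyond them for grey and red. For grey the feed is 0.00137 M min⁻¹. Feed times time over charge is then 0.183, and I carry this feed fraction, the share of the charge the feed can pass to target in the time. Below one, it is the entry for target and the rest stays unreacted; above one, the books close before the time is up, near the full charge, as north does with 101.3 % and 99.2 %.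

grey: target 0.183, unreacted 0.817

amber: feed 0.00392 M min⁻¹, target 0.783, unreacted 0.217

violet: feed fraction 1.55, closed

blue: feed fraction 2.61, closed

red: feed fraction 2.32, closed

So I put grey last and amber fourth, and I leave violet, blue and red unranked.

The forecast, reading the runs as “a solid that keeps the solution saturated”, gives red > blue > violet > amber > grey, with 99.9 % (from 98.5 % to 100 %) first and 17.5 % (from 14.5 % to 21 %) last, which is below my 18.3 %.

The flasks give violet > blue > red > amber > grey: violet 99.0 %, blue 96.6 %, red 92.8 %, amber 82.7 %, grey 15.8 %.

    gas phase ⇌ dissolved gas, rate k1*(csat - [dissolved gas]) (kL = 0.110 s⁻¹)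
    starting material + dissolved gas → target (k = 9.95 M⁻¹ s⁻¹, Ea = 36.0 kJ mol⁻¹)
    starting material → side product (k = 0.00551 s⁻¹, Ea = 77.0 kJ mol⁻¹)
    crystals ⇌ target, rate k4*(cs4 - [target]) while solid is left; crystals form when [target] > cs4 (solubility = 4.00 mM, k = 0.243 s⁻¹)
    solid substrate ⇌ starting material, rate k5*(cs5 - [starting material]) while solid is left; crystals form when [starting material] > cs5 (solubility = 1.80 mM, k = 0.0528 s⁻¹)
    starting material + target ⇌ idle adduct, settled at all times (K = 53.3 M⁻¹, ΔH = −56.0 kJ mol⁻¹)
    (constants at 25 °C)

At 8.00 min grey holds solid substrate 71.7 %, starting material 1.92 %, idle adduct 21.2 % and target 15.8 %, against my feed fraction of 18.3 %, while starting material goes to target 390 times as fast as to side product. With 0.015 M of solid substrate in the neighbour of grey, the same feed gives a feed fraction of 0.733, and that flask holds target 61.3 %, solid substrate 0 %, starting material 4.71 % and idle adduct 67.6 %.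

The runs are calculated with constants of no real substance.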